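Both outer rings are the same butyrylfilicinic acid unit, so one ring synthesis serves twice. With that ring numbered C1 (ring carbonyl), C2 (acyl carbon), C3, C4 (CMe2), C5 and C6 (bridge carbon), everything rests on cutting C1–C6 and C2–C3. Because C4 is quaternary, the four-carbon β-keto ester C6–C5–C4–C3 enolizes only at C6 and its ester carbon C3 cannot enolize. A crossed Claisen acylation (C6 onto C1 of methyl 3-oxohexanoate) followed by Claisen ring closure (C2 onto C3) therefore builds the fully substituted triketone ring from two acyclic esters in one flask. Two such rings are then joined to butyrylphloroglucinol through methylene bridges via a bis-Mannich base.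

Key step: step 1

Remark: compounds 1, 2 and 5 are taken as commercial. The β-triketone and acylphloroglucinol units are drawn as single keto–enol tautomers (for 11 the tautomer of the target SMILES). No compound in the route has a stereocenter.

Step 1
Reactants: 1 methyl 2,2-dimethyl-3-oxobutanoate; 2 methyl 3-oxohexanoate
Product: 4 2-butanoyl-3,5-dihydroxy-4,4-dimethylcyclohexa-2,5-dien-1-one (butyrylfilicinic acid), via methyl 2,2-dimethyl-3,5,7-trioxodecanoate 3 (not isolated)
Conditions: 1, LiN(iPr)2 (1.05 equiv), THF, −78 °C; separately 2 (1.2 equiv), LiN(iPr)2 (1.2 equiv), THF, −78 °C; combine, −78 °C to 60 °C; then aq. HCl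
Reagents that add atoms: none
Why: Kinetic deprotonation of 1 can only take place at the acetyl methyl group (the future C6), and this lithium enolate attacks the ester carbon (future C1) of 2, which is added as its pre-formed lithium enolate so that it cannot protonate the ketone enolate; loss of methoxide gives the triketo ester 3 as its dianion. The carbanion of 3 between the C1 and butanoyl carbonyls (C2) then attacks the non-enolizable ester carbon (C3) in a 6-exo-trig intramolecular Claisen (Dieckmann-type) closure, and a second loss of methoxide gives the enolate of 4. The closest known reaction types are the crossed Claisen acylation of strongly basic enolate anions by lithium salts of β-keto esters and the Claisen cyclization of 3,5,7-triketo esters to acylphloroglucinols. No stereocenter is formed. The step needs C-acylation in preference to O-acylation and Claisen closure in preference to aldol closure: the quaternary C4 removes the α-carbanion that an aldol closure of a triketo ester normally uses and keeps the ester electrophilic, O-acylation products reopen under the methoxide that is set free, and the doubly stabilized β-triketone anion of 4 is the thermodynamic sink.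

Step 2
Reactants: 5 1-(2,4,6-trihydroxyphenyl)butan-1-one
Product: 7 1-[3,5-bis[(dimethylamino)methyl]-2,4,6-trihydroxyphenyl]butan-1-one, via mono-Mannich base 6 (not isolated)
Conditions: 37% aq. CH2O (2.2 equiv), 40% aq. Me2NH (2.5 equiv), pre-mixed, EtOH, 0 °C to rt
Reagents that add atoms: formaldehyde C=O; dimethylamine CNC
Why: Phenolic Mannich reaction, in which the iminium ion from formaldehyde and dimethylamine should attack the only two free ring carbons of 5 (C3 and C5, each flanked by two hydroxyls and para to the third), first to 6 and then to 7, while the pre-mixed excess of amine keeps diarylmethane formation down.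

Step 3
Reactants: 7 1-[3,5-bis[(dimethylamino)methyl]-2,4,6-trihydroxyphenyl]butan-1-one; 4 butyrylfilicinic acid (2 equivalents)
Product: 11 1-[2,4,6-trihydroxy-3,5-bis[(5-butanoyl-2,4-dihydroxy-3,3-dimethyl-6-oxocyclohexa-1,4-dien-1-yl)methyl]phenyl]butan-1-one (the target), via first ortho-quinone methide 8 (not isolated), via mono-adduct 9 (not isolated), via second ortho-quinone methide 10 (not isolated)
Conditions: 4 (2.1 equiv), 1,4-dioxane, 80 °C, N2; then dilute aq. HCl
Reagents that add atoms: none
Why: Alkylation of a 1,3-dicarbonyl carbon nucleophile by a phenolic Mannich base (elimination, then Michael addition), in which the acidic triketone 4 protonates a benzylic amine of 7, hydroxyl-assisted loss of dimethylamine gives the ortho-quinone methide 8, and the enolate of 4 adds through C6, its only unsubstituted ring carbon, with rearomatization to 9; the same sequence on the second arm through 10 should give 11.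

Compound list
1 | methyl 2,2-dimethyl-3-oxobutanoate | CC(=O)C(C)(C)C(=O)OC | starting material
2 | methyl 3-oxohexanoate | CCCC(=O)CC(=O)OC | starting material
3 | methyl 2,2-dimethyl-3,5,7-trioxodecanoate (present as its lithium enolate) | CCCC(=O)CC(=O)CC(=O)C(C)(C)C(=O)OC | intermediate
4 | 2-butanoyl-3,5-dihydroxy-4,4-dimethylcyclohexa-2,5-dien-1-one (butyrylfilicinic acid) | CCCC(=O)C1=C(O)C(C)(C)C(O)=CC1=O | intermediate
5 | 1-(2,4,6-trihydroxyphenyl)butan-1-one | CCCC(=O)c1c(O)cc(O)cc1O | starting material
6 | 1-[3-[(dimethylamino)methyl]-2,4,6-trihydroxyphenyl]butan-1-one | CCCC(=O)c1c(O)cc(O)c(CN(C)C)c1O | intermediate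
7 | 1-[3,5-bis[(dimethylamino)methyl]-2,4,6-trihydroxyphenyl]butan-1-one | CCCC(=O)c1c(O)c(CN(C)C)c(O)c(CN(C)C)c1O | intermediate
8 | 2-butanoyl-4-[(dimethylamino)methyl]-3,5-dihydroxy-6-methylidenecyclohexa-2,4-dien-1-one | CCCC(=O)C1=C(O)C(CN(C)C)=C(O)C(=C)C1=O | intermediate
9 | 1-[3-[(5-butanoyl-2,4-dihydroxy-3,3-dimethyl-6-oxocyclohexa-1,4-dien-1-yl)methyl]-5-[(dimethylamino)methyl]-2,4,6-trihydroxyphenyl]butan-1-one | CCCC(=O)C1=C(O)C(C)(C)C(O)=C(Cc2c(O)c(CN(C)C)c(O)c(C(=O)CCC)c2O)C1=O | intermediate
10 | 2-butanoyl-4-[(5-butanoyl-2,4-dihydroxy-3,3-dimethyl-6-oxocyclohexa-1,4-dien-1-yl)methyl]-3,5-dihydroxy-6-methylidenecyclohexa-2,4-dien-1-one | CCCC(=O)C1=C(O)C(CC2=C(O)C(C)(C)C(O)=C(C(=O)CCC)C2=O)=C(O)C(=C)C1=O | intermediate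
11 | 1-[2,4,6-trihydroxy-3,5-bis[(5-butanoyl-2,4-dihydroxy-3,3-dimethyl-6-oxocyclohexa-1,4-dien-1-yl)methyl]phenyl]butan-1-one | CCCC(=O)C1=C(O)C(C)(C)C(O)=C(Cc2c(O)c(CC3=C(O)C(C)(C)C(O)=C(C(=O)CCC)C3=O)c(O)c(C(=O)CCC)c2O)C1=O | target

Total step count: 3
Longest linear sequence: 2 steps (step 1 or step 2, then step 3)

Steps most likely to fail

1. Step 1. The intermolecular acylation joins two anions and may be too slow. The ketone enolate of 1 could then be lost to proton exchange and self-condensation, and the methoxide set free could cleave unreacted 1 by retro-Claisen fragmentation before 3 forms and closes. The fallback sets out from 5 and comes back at 4: dearomatizing geminal C-methylation of 5 with MeI and NaOMe in MeOH should place both methyl groups on one ring carbon and give 4 directly. It makes no compound outside the list (F0).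

2. Step 3. Loss of amine from 7 may need a temperature at which the methylene bridges exchange between rings by retro-Michael reaction and re-addition, and the quinone methide may add to a second molecule of 7, so that homo-coupled and oligomeric material builds up. The fallback reverses the roles, sets out from 4 and 5 and comes back at 11. Compound 4 would be aminomethylated at C6 (aq. CH2O, aq. Me2NH, EtOH) to the Mannich base 2-butanoyl-6-[(dimethylamino)methyl]-3,5-dihydroxy-4,4-dimethylcyclohexa-2,5-dien-1-one F1. Two equivalents of F1 heated with 5 in 1,4-dioxane should lose dimethylamine to the methylene triketone 2-butanoyl-3-hydroxy-4,4-dimethyl-6-methylidenecyclohex-2-ene-1,5-dione F2. The two free ring carbons of 5 would capture F2 in turn, through the mono-adduct 2-butanoyl-6-[(3-butanoyl-2,4,6-trihydroxyphenyl)methyl]-3,5-dihydroxy-4,4-dimethylcyclohexa-2,5-dien-1-one F3, to give 11.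

3. Step 2. Aminomethylation may not stop cleanly at 7: the mono-Mannich base 6 can lose amine and alkylate a second phloroglucinol ring, and incomplete second aminomethylation would leave amphoteric mixtures that are hard to separate. The fallback sets out from 5 and comes back at 7, with both benzylic carbons introduced at the aldehyde oxidation level. Twofold Rieche formylation of 5 (Cl2CHOMe, TiCl4, CH2Cl2; aqueous work-up) should give the dialdehyde 5-butanoyl-2,4,6-trihydroxybenzene-1,3-dicarbaldehyde F4. Double reductive amination of F4 (Me2NH, NaBH(OAc)3, THF, AcOH) should then give 7.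

Further compounds
F0 | step 1 | none | none
F1 | step 3 | 2-butanoyl-6-[(dimethylamino)methyl]-3,5-dihydroxy-4,4-dimethylcyclohexa-2,5-dien-1-one | CCCC(=O)C1=C(O)C(C)(C)C(O)=C(CN(C)C)C1=O
F2 | step 3 | 2-butanoyl-3-hydroxy-4,4-dimethyl-6-methylidenecyclohex-2-ene-1,5-dione | CCCC(=O)C1=C(O)C(C)(C)C(=O)C(=C)C1=O
F3 | step 3 | 2-butanoyl-6-[(3-butanoyl-2,4,6-trihydroxyphenyl)methyl]-3,5-dihydroxy-4,4-dimethylcyclohexa-2,5-dien-1-one | CCCC(=O)C1=C(O)C(C)(C)C(O)=C(Cc2c(O)cc(O)c(C(=O)CCC)c2O)C1=O
F4 | step 2 | 5-butanoyl-2,4,6-trihydroxybenzene-1,3-dicarbaldehyde | CCCC(=O)c1c(O)c(C=O)c(O)c(C=O)c1O
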